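Everything rests on unmasking the cyclopentene last. In the target this ring (C8, C9, C11, C12, C14) shares C9 and C14 with the α-methylene δ-lactone, and C12 and the methylene-bearing C13 are both bonded to C14. A C14 radical in an isomeric 2-oxabicyclo[2.2.2]octenone, in which C12 is still bonded to C13, should therefore undergo a 1,2-vinyl shift that contracts the cyclohexene C8–C9–C11–C12–C13–C14 to the cyclopentene; the extruded C13 radical is desaturated at its methyl group, delivering the exocyclic methylene in the same operation. The precursor, a tertiary α-bromo ester, is the adduct of an intramolecular 2-pyrone Diels–Alder reaction and is assembled from (S)-epichlorohydrin.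

Key step: step 14

Numbering used throughout (biogenetic): ring A = C1, C2, C3 (OAc), C4 (CMe2), C5 (H), C10; ring B = C5, C6 (O–CH), C7 (CH2), C8 (C–CH3), C9 (C–O), C10; C19 = lactone carbonyl on C10 (closed to O–C6); cyclopentene = C8, C9, C11 (=CH), C12 (=C–CH3), C14 (C–CO2Me); C13 = methylene-bearing carbon, C17 = its lactone carbonyl (closed to O–C9).

Remark 1: 4-methylpent-1-en-3-one (isopropyl vinyl ketone) is treated as a catalogue chemical.
Remark 2: the configuration at C14 in compounds 21 to 25 is drawn for the expected epimer but is inconsequential, because C14 becomes a planar radical in step 14.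

Step 1
Reactants: 1 (S)-epichlorohydrin; 2 isopropenylmagnesium bromide
Product: 3 (S)-1-chloro-4-methylpent-4-en-2-ol
Conditions: CuI (10 mol %), THF, −40 → 0 °C; aq. NH4Cl
Reagents that add atoms: none
Why: Copper-catalysed Grignard opening of the epoxide at its unsubstituted carbon (SN2) should leave the C–O stereocentre, the future C6, untouched.

Step 2
Reactants: 3 (S)-1-chloro-4-methylpent-4-en-2-ol; 4 ethyl acetoacetate
Product: 6 (5R)-3-acetyl-5-(2-methylallyl)dihydrofuran-2(3H)-one as a mixture of C10 epimers, via epoxide 5 (not isolated)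
Conditions: NaOEt (2.1 equiv), EtOH, 0 → 60 °C; dilute HCl to pH 5
Reagents that add atoms: none
Why: Ethoxide closes the chlorohydrin to the epoxide, sodioacetoacetate opens it at the terminal carbon and the alkoxide lactonises (classical acetoacetate–epoxide γ-lactone synthesis), with C6 a spectator.

Step 3
Reactants: 6 (5R)-3-acetyl-5-(2-methylallyl)dihydrofuran-2(3H)-one
Product: 9 (S)-3-acetyl-5-(2-methylallyl)furan-2(5H)-one, via selenide 7 (not isolated), via selenoxide 8 (not isolated)
Conditions: NaH, THF, 0 °C; PhSeCl, −78 °C; then 30 % H2O2, CH2Cl2, 0 °C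
Reagents that add atoms: none
Why: α-Selenenylation of the β-keto lactone enolate and selenoxide syn-elimination (only the C5 hydrogens are β) should give the doubly activated butenolide, which is kept cold and used at once so that enolisation toward the 2-hydroxyfuran does not erode C6.

Step 4
Reactants: 10 4-methylpent-1-en-3-one
Product: 11 tert-butyldimethyl[(4-methylpenta-1,3-dien-3-yl)oxy]silane
Conditions: TBSOTf, Et3N, CH2Cl2, 0 °C
Reagents that add atoms: tert-butyldimethylsilyl triflate CC(C)(C)[Si](C)(C)OS(=O)(=O)C(F)(F)F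
Why: Soft enolisation and O-silylation should give the 2-silyloxy diene, since the isopropyl methine is the only α-hydrogen.

Step 5
Reactants: 9 (S)-3-acetyl-5-(2-methylallyl)furan-2(5H)-one; 11 tert-butyldimethyl[(4-methylpenta-1,3-dien-3-yl)oxy]silane
Product: 12 cis-fused 7a-acetyl-5-(tert-butyldimethylsilyloxy)-4,4-dimethyl-3-(2-methylallyl)-3a,4,7,7a-tetrahydroisobenzofuran-1(3H)-one (C10 acetyl, H5 and C7 on one face)
Conditions: toluene, BHT (cat.), 0 → 40 °C
Reagents that add atoms: none
Why: Normal-demand, strongly asynchronous Diels–Alder reaction in which the nucleophilic CMe2 terminus bonds to the β-carbon C5 and the CH2 terminus to C10; the diene should add anti to the 2-methylallyl group on C6 and suprafacially, which sets C5 and C10 from C6 and builds ring A with its gem-dimethyl group and masked C3 ketone.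

Step 6
Reactants: 13 methyl 2-methyl-3-oxobutanoate
Product: 14 methyl (Z)-2-methyl-3-(trifluoromethylsulfonyloxy)but-2-enoate
Conditions: Tf2O, sat. aq. LiOH, toluene, 5 °C
Reagents that add atoms: triflic anhydride O=S(=O)(OS(=O)(=O)C(F)(F)F)C(F)(F)F
Why: O-Triflation of the chelated β-keto ester enolate should favour the Z enol triflate; the geometry is in any case levelled later through a dienolate.

Step 7
Reactants: 12 cis-fused acetyl lactone silyl enol ether; 14 methyl (Z)-2-methyl-3-(trifluoromethylsulfonyloxy)but-2-enoate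
Product: 16 methyl (Z)-2,3-dimethyl-5-oxopent-2-enoate carrying the bicyclic lactone at C5 of the chain (C9 ketone on C10), via lithium enolate 15 (not isolated)
Conditions: LiN(SiMe3)2 (2.2 equiv), THF, −78 °C; then 14, Pd2(dba)3 (2.5 mol %), XPhos (10 mol %), −78 → 45 °C; aq. NH4Cl
Reagents that add atoms: none
Why: Palladium-catalysed α-alkenylation of a ketone enolate: only the acetyl methyl group (C11) can be deprotonated because C10 is quaternary and C3 is masked, and zerovalent palladium should insert into the enol triflate and couple it to C11.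

Step 8
Reactants: 16 δ-keto enoate
Product: 18 cis-fused 7a-(3,4-dimethyl-2-oxo-2H-pyran-6-yl)-4,4-dimethyl-3-(2-methylallyl)hexahydroisobenzofuran-1,5-dione, via pyrone silyl enol ether 17 (not isolated)
Conditions: DBU, toluene, 60 °C; then 1 M HCl, THF, 23 °C
Reagents that add atoms: none
Why: DBU should generate the C11 dienolate whose oxygen attacks the ester (enol lactonisation, the 2-pyrone being the thermodynamic sink from either alkene isomer), and dilute acid then hydrolyses the silyl enol ether to the C3 ketone.

Step 9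
Reactants: 18 pyrone ketone; 19 methyl acrylate
Product: 20 methyl (E)-3-methyl-4-[bicyclic pyronyl lactone-3-yl]but-2-enoate (C7H2–C8(CH3)=C14H–CO2Me on C6)
Conditions: second-generation Hoveyda–Grubbs catalyst (10 mol %), 19 (10 equiv), CH2Cl2, 40 °C
Reagents that add atoms: none
Why: Olefin cross-metathesis of the 1,1-disubstituted alkene with excess acrylate should give the E enoate; it is installed only now because its C7 hydrogens would allow base-induced β-elimination of the C6 lactone oxygen, and any Z isomer converges after step 14.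

Step 10
Reactants: 20 pyrone enoate
Product: 21 bridged lactone adduct (2-oxabicyclo[2.2.2]oct-5-en-3-one spanning C9 and C13; ring B closed; C14–H with CO2Me syn to the C11=C12 bridge; C3 ketone)
Conditions: toluene (0.01 M), BHT, 120 °C, sealed tube
Reagents that add atoms: none
Why: Intramolecular Diels–Alder reaction of the 2-pyrone diene (C9=C11–C12=C13) with the enoate; the C19→C6 γ-lactone forces C8 to reach C9 gauche to C19 with the tether under the O–C17 edge of the pyrone and the ester endo, which should set C9 and C8 (and with them C13) relative to C10, while the C14 configuration is irrelevant.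

Step 11
Reactants: 21 bridged lactone ketone
Product: 22 axial C3 alcohol (OH cis to H5)
Conditions: LiBH(s-Bu)3 (1.1 equiv), THF, −78 °C; aq. NH4Cl
Reagents that add atoms: none
Why: The bulky trialkylborohydride should attack the 4,4-dimethyl-3-ketone from the equatorial direction, as with 3-oxo triterpenoids, to give the axial alcohol, and the ketone reacts far faster than the lactones and the ester at −78 °C.

Step 12
Reactants: 22 axial C3 alcohol
Product: 24 C14 bromide (tertiary α-bromo ester; free C3–OH), via dilithium alkoxide enolate 23 (not isolated)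
Conditions: LiN(i-Pr)2 (2.5 equiv), THF, −78 → −40 °C; BrCCl2CCl2Br, −78 °C; aq. NH4Cl
Reagents that add atoms: 1,2-dibromo-1,1,2,2-tetrachloroethane BrC(Cl)(Cl)C(Cl)(Cl)Br
Why: Enolate bromination: after alkoxide formation C14–H is the only acidic C–H left (both lactones lack α-hydrogens), and the ester enolate should be brominated by the positive-bromine donor; either C14 epimer serves.

Step 13
Reactants: 24 C14 bromide
Product: 25 C14 bromide 3-acetate
Conditions: Ac2O, DMAP, pyridine, CH2Cl2, 23 °C
Reagents that add atoms: acetic anhydride CC(=O)OC(C)=O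
Why: DMAP-catalysed acetylation of the hindered axial alcohol; the tertiary bromide has no β-hydrogen and cannot eliminate.

Step 14
Reactants: 25 C14 bromide 3-acetate
Product: 28 target, via C14 radical 26 (not isolated), via C13 radical 27 (not isolated)
Conditions: fac-Ir(ppy)3 (2 mol %), Co(dmgH)2(py)Cl (10 mol %), K2HPO4 (2 equiv), degassed MeCN, blue LEDs (450 nm), 25 °C
Reagents that add atoms: none
Why: Proposed new method: excited fac-Ir(ppy)3 should cleave the tertiary C14–Br bond reductively, the electrophilic C14 radical adds 3-exo-trig to C12 of the C11=C12 bond held over it and the cyclopropylcarbinyl stage reopens by scission of C12–C13, a net 1,2-vinyl shift that contracts the cyclohexene C8–C9–C11–C12–C13–C14 to the cyclopentene C8–C9–C11–C12–C14 and turns the 2-oxabicyclo[2.2.2]octenone into the 2-oxabicyclo[3.2.1]octenone; divalent cobalt then takes a hydrogen atom from the methyl group of the C13 radical to give the exocyclic methylene, and the cobalt hydride is deprotonated and reoxidised by the iridium to close both cycles. The closest known reaction types are the homoallyl–cyclopropylcarbinyl–homoallyl rearrangement of bicyclo[2.2.2]oct-5-en-2-yl radicals to bicyclo[3.2.1]oct-6-en-2-yl radicals and photoredox/cobaloxime dehydrohalogenation, which have not been combined on a lactone-bridged system. The only ring closed is the cyclopentene, by 3-exo-trig attack followed by ring reopening. The new stereocentre C14 is fixed by the cage, because C12 can only reach the lobe of the C14 orbital that faces the alkene bridge while C8 and C13 stay bonded. The step needs vinyl migration in preference to lactone-acyl migration and termination only after the shift: ester-type acyl shifts are orders of magnitude slower, the C14 radical has no β-hydrogen (C8 and C13 are quaternary) and its C8–C9 bond lies in the nodal plane, whereas the C13 radical offers only its methyl hydrogens, so desaturation should be irreversible and exocyclic and should pull the radical equilibrium toward the less strained [3.2.1] lactone.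

Compound list
1 | (S)-epichlorohydrin | ClC[C@@H]1CO1 | starting material
2 | isopropenylmagnesium bromide | C=C(C)[Mg]Br | starting material
3 | (S)-1-chloro-4-methylpent-4-en-2-ol | C=C(C)C[C@H](O)CCl | intermediate
4 | ethyl acetoacetate | CCOC(=O)CC(C)=O | starting material
5 | (S)-2-(2-methylallyl)oxirane (not isolated) | C=C(C)C[C@H]1CO1 | intermediate
6 | (5R)-3-acetyl-5-(2-methylallyl)dihydrofuran-2(3H)-one, C10 epimers | C=C(C)C[C@H]1CC(C(C)=O)C(=O)O1 | intermediate
7 | (5S)-3-acetyl-5-(2-methylallyl)-3-(phenylselanyl)dihydrofuran-2(3H)-one (not isolated) | C=C(C)C[C@H]1CC(C(C)=O)([Se]c2ccccc2)C(=O)O1 | intermediate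
8 | selenoxide of 7 (not isolated) | C=C(C)C[C@H]1CC(C(C)=O)([Se](=O)c2ccccc2)C(=O)O1 | intermediate
9 | (S)-3-acetyl-5-(2-methylallyl)furan-2(5H)-one | C=C(C)C[C@H]1C=C(C(C)=O)C(=O)O1 | intermediate
10 | 4-methylpent-1-en-3-one | C=CC(=O)C(C)C | starting material
11 | tert-butyldimethyl[(4-methylpenta-1,3-dien-3-yl)oxy]silane | C=CC(O[Si](C)(C)C(C)(C)C)=C(C)C | intermediate
12 | cis-fused 7a-acetyl-5-(tert-butyldimethylsilyloxy)-4,4-dimethyl-3-(2-methylallyl)-3a,4,7,7a-tetrahydroisobenzofuran-1(3H)-one; acetyl, H-3a and 2-methylallyl on one face | CC(=O)[C@]12CC=C(O[Si](C)(C)C(C)(C)C)C(C)(C)[C@H]1[C@H](CC(C)=C)OC2=O | intermediate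
13 | methyl 2-methyl-3-oxobutanoate | COC(=O)C(C)C(C)=O | starting material
14 | methyl (Z)-2-methyl-3-(trifluoromethylsulfonyloxy)but-2-enoate | COC(=O)/C(C)=C(C)\OS(=O)(=O)C(F)(F)F | intermediate
15 | lithium enolate of 12 at the acetyl group (not isolated) | [Li+].C=C([O-])[C@]12CC=C(O[Si](C)(C)C(C)(C)C)C(C)(C)[C@H]1[C@H](CC(C)=C)OC2=O | intermediate
16 | methyl (Z)-2,3-dimethyl-5-oxo-5-(bicyclic lactone-7a-yl)pent-2-enoate (C9 ketone on C10, silyl enol ether retained) | COC(=O)/C(C)=C(C)\CC(=O)[C@]12CC=C(O[Si](C)(C)C(C)(C)C)C(C)(C)[C@H]1[C@H](CC(C)=C)OC2=O | intermediate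
17 | 3,4-dimethyl-2-pyrone bearing the bicyclic lactone silyl enol ether at C6 of the pyrone (not isolated) | O=C1OC(=CC(C)=C1C)[C@]23CC=C(O[Si](C)(C)C(C)(C)C)C(C)(C)[C@H]2[C@H](CC(C)=C)OC3=O | intermediate
18 | cis-fused 7a-(3,4-dimethyl-2-oxo-2H-pyran-6-yl)-4,4-dimethyl-3-(2-methylallyl)hexahydroisobenzofuran-1,5-dione | O=C1OC(=CC(C)=C1C)[C@]23CCC(=O)C(C)(C)[C@H]2[C@H](CC(C)=C)OC3=O | intermediate
19 | methyl acrylate | C=CC(=O)OC | starting material
20 | methyl (E)-3-methyl-4-[7a-(3,4-dimethyl-2-oxo-2H-pyran-6-yl)-4,4-dimethyl-1,5-dioxo-octahydroisobenzofuran-3-yl]but-2-enoate | O=C1OC(=CC(C)=C1C)[C@]23CCC(=O)C(C)(C)[C@H]2[C@H](C/C(C)=C/C(=O)OC)OC3=O | intermediate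
21 | Diels–Alder adduct: C9–O–C17(=O)–C13 lactone bridging cyclohexene C8/C9/C11=C12/C13/C14; 8-CH3 and 14-CO2Me syn to the alkene bridge; C19→C6 γ-lactone; C3 ketone | C[C@@]12C(=O)O[C@@]3(C=C1C)[C@](C)(C[C@@H]4OC(=O)[C@]35CCC(=O)C(C)(C)[C@@H]45)[C@H]2C(=O)OC | intermediate
22 | axial C3 alcohol of 21 (OH cis to H5) | C[C@@]12C(=O)O[C@@]3(C=C1C)[C@](C)(C[C@@H]4OC(=O)[C@]35CC[C@H](O)C(C)(C)[C@@H]45)[C@H]2C(=O)OC | intermediate
23 | dilithium C3 alkoxide / C14 ester enolate of 22 (not isolated) | [Li+].[Li+].C[C@@]12C(=O)O[C@@]3(C=C1C)[C@](C)(C[C@@H]4OC(=O)[C@]35CC[C@H]([O-])C(C)(C)[C@@H]45)C2=C([O-])OC | intermediate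
24 | C14 bromide of 22 (tertiary α-bromo ester, free C3–OH) | C[C@@]12C(=O)O[C@@]3(C=C1C)[C@](C)(C[C@@H]4OC(=O)[C@]35CC[C@H](O)C(C)(C)[C@@H]45)[C@@]2(Br)C(=O)OC | intermediate
25 | C14 bromide 3-acetate | C[C@@]12C(=O)O[C@@]3(C=C1C)[C@](C)(C[C@@H]4OC(=O)[C@]35CC[C@H](OC(C)=O)C(C)(C)[C@@H]45)[C@@]2(Br)C(=O)OC | intermediate
26 | C14 radical of the [2.2.2] lactone (not isolated) | C[C@@]12C(=O)O[C@@]3(C=C1C)[C@](C)(C[C@@H]4OC(=O)[C@]35CC[C@H](OC(C)=O)C(C)(C)[C@@H]45)[C]2C(=O)OC | intermediate
27 | rearranged C13 radical of the [3.2.1] lactone (not isolated) | C[C]1C(=O)O[C@@]23C=C(C)[C@]1(C(=O)OC)[C@@]2(C)C[C@@H]1OC(=O)[C@]32CC[C@H](OC(C)=O)C(C)(C)[C@@H]12 | intermediate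
28 | target | C=C1C(=O)O[C@@]23C=C(C)[C@]1(C(=O)OC)[C@@]2(C)C[C@@H]1OC(=O)[C@]32CC[C@H](OC(C)=O)C(C)(C)[C@@H]12 | target

Total step count: 14. Longest linear sequence: 12 steps (1, 2, 3, 5, 7, 8, 9, 10, 11, 12, 13, 14); steps 4 and 6 prepare the diene and the enol triflate.

Steps most likely to fail

1. Step 14 (proposed new method). The C14 radical may be reduced back to the C–H ester before it rearranges, or cobalt may fail to intercept the hindered C13 radical, which would then add to the product acrylate. The fallback sets out from 24 and uses known chemistry. Heating 24 with Bu3SnH and AIBN (benzene, 80 °C, syringe-pump addition), the established tin hydride protocol for the bicyclo[2.2.2]octenyl to bicyclo[3.2.1]octenyl radical rearrangement, should give the ring-contracted α-methyl δ-lactone alcohol F1 as C13 epimers. Selenenylation of its lactone enolate (LiN(i-Pr)2, 2.2 equiv, then PhSeBr) should give the α-phenylselanyl lactone F2. Oxidation (H2O2, pyridine) and syn-elimination, which can only take a methyl hydrogen, should give the 3-O-deacetyl derivative F3 of the target, and acetylation (Ac2O, DMAP) comes back to the route at 28.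

2. Step 10. The cycloaddition, which creates three quaternary carbons, may be too slow below the temperature at which the bridged lactone extrudes CO2, or the dienophile may add to the other pyrone face. The fallback sets out from 18 and activates the dienophile as an aldehyde. Cross-metathesis with crotonaldehyde (second-generation Hoveyda–Grubbs catalyst) should give the (E)-enal F4. A Me2AlCl-promoted intramolecular Diels–Alder reaction at −40 to 0 °C should give the bridged lactone aldehyde F5. Pinnick oxidation (NaClO2, NaH2PO4, 2-methyl-2-butene) should give the carboxylic acid F6, and esterification with TMSCHN2 in MeOH comes back to the route at 21.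

3. Step 7. Triflyl transfer from the activated enol triflate to the lithium enolate may outrun oxidative addition, or coupling at the fully substituted alkenylpalladium centre may stall. The fallback sets out from 12 and builds the pyrone from an alkyne. Enolisation with LiN(i-Pr)2 and trapping with ClP(O)(OEt)2 should give the enol diethyl phosphate F7 (not isolated), and further LiN(i-Pr)2 (2.2 equiv) should eliminate it to the terminal alkyne F8. Sonogashira coupling with 14 (PdCl2(PPh3)2, CuI, Et3N) should give the (Z)-enynoate F9, and 1 M HCl should unmask the C3 ketone to give the keto enynoate F10. Gold-catalysed 6-endo cyclisation of the ester carbonyl onto the alkyne (AuCl(PPh3), AgOTf, wet CH2Cl2) then comes back to the route at 18.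

Further compounds
F1 | step 14 | ring-contracted α-methyl δ-lactone alcohol (C13 epimers) | CC1C(=O)O[C@@]23C=C(C)[C@]1(C(=O)OC)[C@@]2(C)C[C@@H]1OC(=O)[C@]32CC[C@H](O)C(C)(C)[C@@H]12
F2 | step 14 | C13 phenylselanyl derivative of F1 | CC1([Se]c4ccccc4)C(=O)O[C@@]23C=C(C)[C@]1(C(=O)OC)[C@@]2(C)C[C@@H]1OC(=O)[C@]32CC[C@H](O)C(C)(C)[C@@H]12
F3 | step 14 | 3-O-deacetyl derivative of the target | C=C1C(=O)O[C@@]23C=C(C)[C@]1(C(=O)OC)[C@@]2(C)C[C@@H]1OC(=O)[C@]32CC[C@H](O)C(C)(C)[C@@H]12
F4 | step 10 | (E)-3-methyl-4-[7a-(3,4-dimethyl-2-oxo-2H-pyran-6-yl)-4,4-dimethyl-1,5-dioxo-octahydroisobenzofuran-3-yl]but-2-enal | O=C1OC(=CC(C)=C1C)[C@]23CCC(=O)C(C)(C)[C@H]2[C@H](C/C(C)=C/C=O)OC3=O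
F5 | step 10 | C14 aldehyde analogue of 21 | C[C@@]12C(=O)O[C@@]3(C=C1C)[C@](C)(C[C@@H]4OC(=O)[C@]35CCC(=O)C(C)(C)[C@@H]45)[C@H]2C=O
F6 | step 10 | C14 carboxylic acid analogue of 21 | C[C@@]12C(=O)O[C@@]3(C=C1C)[C@](C)(C[C@@H]4OC(=O)[C@]35CCC(=O)C(C)(C)[C@@H]45)[C@H]2C(=O)O
F7 | step 7 | enol diethyl phosphate of 12 (not isolated) | C=C(OP(=O)(OCC)OCC)[C@]12CC=C(O[Si](C)(C)C(C)(C)C)C(C)(C)[C@H]1[C@H](CC(C)=C)OC2=O
F8 | step 7 | C10 ethynyl lactone silyl enol ether | C#C[C@]12CC=C(O[Si](C)(C)C(C)(C)C)C(C)(C)[C@H]1[C@H](CC(C)=C)OC2=O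
F9 | step 7 | methyl (Z)-2,3-dimethylpent-2-en-4-ynoate carrying the bicyclic lactone silyl enol ether at C5 | COC(=O)/C(C)=C(C)\C#C[C@]12CC=C(O[Si](C)(C)C(C)(C)C)C(C)(C)[C@H]1[C@H](CC(C)=C)OC2=O
F10 | step 7 | C3 ketone of F9 | COC(=O)/C(C)=C(C)\C#C[C@]12CCC(=O)C(C)(C)[C@H]1[C@H](CC(C)=C)OC2=O
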